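**Strategy.** The two pyranone rings (rings C and C'') are opened at their carbonyl carbons. C4 and C4'' are isolated one-carbon units, each lying between a ring A carbon (C4a, C4a'') and the C3–C3'' bond, so both can be brought in as carbon monoxide across an alkyne that already carries C2, C2'' and both aryl ether oxygens. A single oxidative palladium-catalysed double carbonylation should convert the C2-symmetric (R,R)-1,4-bis(4-methoxyphenyl)but-2-yne-1,4-diol bis(aryl ether), which bears a pinacol boronate ortho to each ether oxygen, into the (Z)-3,3''-bichromanylidene-4,4''-dione, forming four C–C bonds and both heterocycles. Alkene reduction, equilibration of C3/C3'' and debenzylation complete the synthesis.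

Key step: step 9

Remark on numbering: flavanone numbering (O1, C2, C3, C4, C4a, C5–C8, C8a; doubly primed in the second unit) is used for the bichromanone core.
Assumption: 2-bromo-1-iodo-3-methoxybenzene (2-bromo-3-iodoanisole) is taken as a catalogue compound.
Assumption: (S,S)-ProPhenol is written for Si-face alkynyl delivery in steps 4 and 6; should an MTPA-ester check of 12 show the opposite sense, the (R,R) ligand would be used in both steps.

**Step 1**
Reactants: 1 2-bromo-1-iodo-3-methoxybenzene; 2 bis(pinacolato)diboron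
Product: 4 4-bromo-3-iodo-5-methoxyphenol, via arylboronate 3 (not isolated)
Conditions: [Ir(OMe)(cod)]2 (1.5 mol %), 4,4'-di-tert-butyl-2,2'-bipyridine (3 mol %), THF, 50 °C; then 30% aq. H2O2, NaOH, 0 °C to rt; HCl work-up
Reagents that add atoms: hydrogen peroxide, OO
Why: Iridium-catalysed C–H borylation is sterically controlled and in a 1,2,3-trisubstituted benzene reaches only C5, the one C–H with no ortho neighbour (aryl halides are tolerated), and peroxide oxidation then converts the C–B bond into the phenol at the same carbon (one-pot borylation/oxidation).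

**Step 2**
Reactants: 4 4-bromo-3-iodo-5-methoxyphenol
Product: 5 5-(benzyloxy)-2-bromo-1-iodo-3-methoxybenzene
Conditions: BnBr, K2CO3, DMF, rt
Reagents that add atoms: benzyl bromide, BrCc1ccccc1
Why: Williamson etherification of the phenoxide with benzyl bromide; the benzyl ether is the only protecting group of the route and masks the future 7-OH until the last step.

**Step 3**
Reactants: 5 5-(benzyloxy)-2-bromo-1-iodo-3-methoxybenzene; 6 1,3,5-trimethoxybenzene
Product: 8 [5-(benzyloxy)-2-bromo-3-methoxyphenyl](2,4,6-trimethoxyphenyl)iodonium 4-methylbenzenesulfonate, via hydroxy(tosyloxy)iodane 7 (not isolated)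
Conditions: mCPBA (1.1 equiv), TsOH·H2O (1.1 equiv), MeCN, rt to 50 °C; then 6 (1.1 equiv), rt
Reagents that add atoms: p-toluenesulfonic acid, Cc1ccc(S(=O)(=O)O)cc1
Why: Peracid oxidation gives the hydroxy(tosyloxy)iodane of trivalent iodine, which substitutes the very electron-rich 1,3,5-trimethoxybenzene (electrophilic aromatic substitution) in the established one-pot synthesis of aryl(2,4,6-trimethoxyphenyl)iodonium tosylates.

**Step 4**
Reactants: 9 4-methoxybenzaldehyde; 10 ethynyltrimethylsilane
Product: 12 (S)-1-(4-methoxyphenyl)prop-2-yn-1-ol, via silylated alkynol 11 (not isolated)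
Conditions: (S,S)-ProPhenol (10 mol %), Ph3P=O (20 mol %), Me2Zn (3 equiv), 10 (3 equiv), toluene, 0 °C; NH4Cl work-up; then K2CO3 (cat.), MeOH, rt
Reagents that add atoms: none
Why: Zinc–ProPhenol-catalysed enantioselective alkynylation of an aromatic aldehyde, in which the dinuclear zinc catalyst delivers the alkynyl group to the Si face and so sets the carbinol centre (R in 11, called S in 12 only because desilylation changes the CIP ranking), followed by mild methanolysis of the alkynylsilane.

**Step 5**
Reactants: 12 (S)-1-(4-methoxyphenyl)prop-2-yn-1-ol; 8 [5-(benzyloxy)-2-bromo-3-methoxyphenyl](2,4,6-trimethoxyphenyl)iodonium 4-methylbenzenesulfonate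
Product: 14 5-(benzyloxy)-2-bromo-1-methoxy-3-{[(1S)-1-(4-methoxyphenyl)prop-2-yn-1-yl]oxy}benzene, via sodium alkoxide 13 (not isolated)
Conditions: NaH (1.05 equiv), toluene, 0 °C; then 8 (1.2 equiv), 0 °C to rt
Reagents that add atoms: none
Why: Metal-free O-arylation of an alkoxide with a diaryliodonium salt (ligand coupling at trivalent iodine): the trimethoxyphenyl group stays on iodine as the dummy ligand, the ortho-bromo aryl group migrates to oxygen, and because the carbinol C–O bond is never broken the configuration is retained.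

**Step 6**
Reactants: 14 5-(benzyloxy)-2-bromo-1-methoxy-3-{[(1S)-1-(4-methoxyphenyl)prop-2-yn-1-yl]oxy}benzene; 9 4-methoxybenzaldehyde
Product: 15 (1R,4R)-4-[5-(benzyloxy)-2-bromo-3-methoxyphenoxy]-1,4-bis(4-methoxyphenyl)but-2-yn-1-ol
Conditions: (S,S)-ProPhenol (20 mol %), Ph3P=O (40 mol %), Me2Zn (3 equiv), 9 (2 equiv), toluene, 0 °C; NH4Cl work-up
Reagents that add atoms: none
Why: Second zinc–ProPhenol alkynylation with the same ligand: catalyst-controlled Si-face addition of the alkynylzinc derived from 14 sets the new carbinol centre R (the remote ether centre has little say), Me2Zn leaves the aryl bromide alone, and any C1 epimer is removed by chromatography.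

**Step 7**
Reactants: 15 (1R,4R)-4-[5-(benzyloxy)-2-bromo-3-methoxyphenoxy]-1,4-bis(4-methoxyphenyl)but-2-yn-1-ol; 8 [5-(benzyloxy)-2-bromo-3-methoxyphenyl](2,4,6-trimethoxyphenyl)iodonium 4-methylbenzenesulfonate
Product: 17 (1R,4R)-1,4-bis[5-(benzyloxy)-2-bromo-3-methoxyphenoxy]-1,4-bis(4-methoxyphenyl)but-2-yne, via sodium alkoxide 16 (not isolated)
Conditions: NaH (1.05 equiv), toluene, 0 °C; then 8 (1.2 equiv), 0 °C to rt
Reagents that add atoms: none
Why: Same retentive iodonium O-arylation as in step 5, now on the internal propargylic alkoxide, completing the C2-symmetric diether without touching either stereocentre.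

**Step 8**
Reactants: 17 (1R,4R)-1,4-bis[5-(benzyloxy)-2-bromo-3-methoxyphenoxy]-1,4-bis(4-methoxyphenyl)but-2-yne
Product: 19 (1R,4R)-1,4-bis[5-(benzyloxy)-3-methoxy-2-(4,4,5,5-tetramethyl-1,3,2-dioxaborolan-2-yl)phenoxy]-1,4-bis(4-methoxyphenyl)but-2-yne, via dilithio species 18 (not isolated)
Conditions: n-BuLi (2.2 equiv), THF, −78 °C, 15 min; then 2-isopropoxy-4,4,5,5-tetramethyl-1,3,2-dioxaborolane (3 equiv), −78 °C to rt; NH4Cl work-up; buffered silica
Reagents that add atoms: 2-isopropoxy-4,4,5,5-tetramethyl-1,3,2-dioxaborolane, CC(C)OB1OC(C)(C)C(C)(C)O1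
Why: Bromine–lithium exchange at −78 °C is much faster than deprotonation or addition to the alkyne, and the 2,6-dioxygenated aryllithium is trapped by the alkoxyboronate (lithiation–borylation); a palladium-catalysed borylation is avoided here because an arylpalladium bromide would add across the tethered alkyne.

**Step 9**
Reactants: 19 (1R,4R)-1,4-bis[5-(benzyloxy)-3-methoxy-2-(4,4,5,5-tetramethyl-1,3,2-dioxaborolan-2-yl)phenoxy]-1,4-bis(4-methoxyphenyl)but-2-yne
Product: 20 (Z)-7,7'-bis(benzyloxy)-5,5'-dimethoxy-2,2'-bis(4-methoxyphenyl)-[3,3'-bichromanylidene]-4,4'-dione with C2 and C2' arranged as in the target (formally 2R,2'R)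
Conditions: Pd(OAc)2 (10 mol %), 1,4-benzoquinone (1.5 equiv), AcOH (2 equiv), CO (20 bar), 1,4-dioxane (0.01 M), 50 °C; aqueous work-up
Reagents that add atoms: carbon monoxide, [C-]#[O+]
Why: Proposed new method: one boronate transmetalates to divalent palladium and the aryl–palladium bond inserts CO; the aroylpalladium adds syn across the alkyne in a 6-exo-dig closure of the first pyranone (C4a–C4, C4–C3), the ketone-chelated vinylpalladium inserts a second CO, and intramolecular transmetalation of the second boronate followed by reductive elimination from a seven-membered acyl(aryl)palladacycle closes the second pyranone (C3''–C4'', C4''–C4a''), after which benzoquinone returns zerovalent palladium to the divalent state. The closest known reactions are the cyclic acylpalladation of tethered alkynes by aroylpalladium species and the Pd(OAc)2/benzoquinone oxidative carbonylation of arylboron reagents; joining them in one catalytic cycle on an ynediol diether is new. No stereocentre is created: C2 and C2'' are spectators, and the Z geometry follows from syn acylpalladation and CO insertion with retention at the vinyl carbon. The selectivity needed is CO insertion before each C–C bond formation, against 5-exo arylpalladation of the alkyne and direct aryl–vinyl coupling; the two ortho oxygen substituents flanking each C–B bond, the fully substituted propargylic carbons and the high CO pressure should secure it, while high dilution keeps the second coupling intramolecular. Zerovalent palladium has no easy oxidative addition into these propargylic C–O bonds, so the ether linkages should stay intact during turnover.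

**Step 10**
Reactants: 20 (Z)-7,7'-bis(benzyloxy)-5,5'-dimethoxy-2,2'-bis(4-methoxyphenyl)-[3,3'-bichromanylidene]-4,4'-dione
Product: 21 (2S,2''S)-7,7''-bis(benzyloxy)-5,5''-dimethoxy-2,2''-bis(4-methoxyphenyl)-3,3''-bichromane-4,4''-dione as a mixture of C3/C3'' epimers
Conditions: Zn dust (10 equiv), AcOH/THF 1:1, 0 °C to rt
Reagents that add atoms: none
Why: Dissolving-metal conjugate reduction of an ene-1,4-dione, in which protonation of the zinc enolates by acetic acid should outrun β-elimination of the aryloxide; C2 and C2'' are untouched and C3/C3'' arise as a mixture that step 11 corrects.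

**Step 11**
Reactants: 21 (2S,2''S)-7,7''-bis(benzyloxy)-5,5''-dimethoxy-2,2''-bis(4-methoxyphenyl)-3,3''-bichromane-4,4''-dione (epimer mixture)
Product: 22 (2S,3R,2''S,3''R)-7,7''-di-O-benzyl-4',4''',5,5''-tetramethylchamaejasmin
Conditions: TsOH·H2O (0.2 equiv), CHCl3, 40 °C
Reagents that add atoms: none
Why: Acid-catalysed enolisation epimerises only the α-carbons C3 and C3'' and should funnel the mixture to the thermodynamic isomer with both rings 2,3-trans (all substituents pseudo-equatorial), so the fixed C2/C2'' centres dictate 3R,3''R; acid is preferred to base, which could open the pyranone by retro-oxa-Michael reaction and scramble C2.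

**Step 12**
Reactants: 22 (2S,3R,2''S,3''R)-7,7''-di-O-benzyl-4',4''',5,5''-tetramethylchamaejasmin
Product: 23 4',4''',5,5''-tetramethylchamaejasmin (2S,3R,2''S,3''R)
Conditions: H2 (1 atm), 10% Pd/C, EtOAc/THF, rt
Reagents that add atoms: none
Why: Hydrogenolysis of the two benzyl aryl ethers under neutral conditions, which aryl methyl ethers, aryl ketones and the cyclic C2–O bonds should survive at 1 atm and which cannot epimerise C3.

**Compound list**
1 | 2-bromo-1-iodo-3-methoxybenzene | COc1cccc(I)c1Br | starting material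
2 | bis(pinacolato)diboron | CC1(C)OB(OC1(C)C)B1OC(C)(C)C(C)(C)O1 | starting material
3 | 2-(4-bromo-3-iodo-5-methoxyphenyl)-4,4,5,5-tetramethyl-1,3,2-dioxaborolane | COc1cc(B2OC(C)(C)C(C)(C)O2)cc(I)c1Br | intermediate
4 | 4-bromo-3-iodo-5-methoxyphenol | COc1cc(O)cc(I)c1Br | intermediate
5 | 5-(benzyloxy)-2-bromo-1-iodo-3-methoxybenzene | COc1cc(OCc2ccccc2)cc(I)c1Br | intermediate
6 | 1,3,5-trimethoxybenzene | COc1cc(OC)cc(OC)c1 | starting material
7 | [5-(benzyloxy)-2-bromo-3-methoxyphenyl](hydroxy)(tosyloxy)-λ3-iodane | COc1cc(OCc2ccccc2)cc(I(O)OS(=O)(=O)c2ccc(C)cc2)c1Br | intermediate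
8 | [5-(benzyloxy)-2-bromo-3-methoxyphenyl](2,4,6-trimethoxyphenyl)iodonium 4-methylbenzenesulfonate | COc1cc(OC)c([I+]c2cc(OCc3ccccc3)cc(OC)c2Br)c(OC)c1.Cc1ccc(S(=O)(=O)[O-])cc1 | intermediate
9 | 4-methoxybenzaldehyde | COc1ccc(C=O)cc1 | starting material
10 | ethynyltrimethylsilane | C#C[Si](C)(C)C | starting material
11 | (R)-1-(4-methoxyphenyl)-3-(trimethylsilyl)prop-2-yn-1-ol | COc1ccc([C@H](C#C[Si](C)(C)C)O)cc1 | intermediate
12 | (S)-1-(4-methoxyphenyl)prop-2-yn-1-ol | COc1ccc([C@H](C#C)O)cc1 | intermediate
13 | sodium (S)-1-(4-methoxyphenyl)prop-2-yn-1-olate | COc1ccc([C@H](C#C)[O-])cc1.[Na+] | intermediate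
14 | 5-(benzyloxy)-2-bromo-1-methoxy-3-{[(1S)-1-(4-methoxyphenyl)prop-2-yn-1-yl]oxy}benzene | COc1ccc([C@H](C#C)Oc2cc(OCc3ccccc3)cc(OC)c2Br)cc1 | intermediate
15 | (1R,4R)-4-[5-(benzyloxy)-2-bromo-3-methoxyphenoxy]-1,4-bis(4-methoxyphenyl)but-2-yn-1-ol | COc1ccc([C@H](C#C[C@H](O)c2ccc(OC)cc2)Oc2cc(OCc3ccccc3)cc(OC)c2Br)cc1 | intermediate
16 | sodium (1R,4R)-4-[5-(benzyloxy)-2-bromo-3-methoxyphenoxy]-1,4-bis(4-methoxyphenyl)but-2-yn-1-olate | COc1ccc([C@H](C#C[C@H]([O-])c2ccc(OC)cc2)Oc2cc(OCc3ccccc3)cc(OC)c2Br)cc1.[Na+] | intermediate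
17 | (1R,4R)-1,4-bis[5-(benzyloxy)-2-bromo-3-methoxyphenoxy]-1,4-bis(4-methoxyphenyl)but-2-yne | COc1ccc([C@H](C#C[C@H](Oc2cc(OCc3ccccc3)cc(OC)c2Br)c2ccc(OC)cc2)Oc2cc(OCc3ccccc3)cc(OC)c2Br)cc1 | intermediate
18 | dilithio analogue of 17 (each bromine replaced by lithium) | COc1ccc([C@H](C#C[C@H](Oc2cc(OCc3ccccc3)cc(OC)c2[Li])c2ccc(OC)cc2)Oc2cc(OCc3ccccc3)cc(OC)c2[Li])cc1 | intermediate
19 | (1R,4R)-1,4-bis[5-(benzyloxy)-3-methoxy-2-(4,4,5,5-tetramethyl-1,3,2-dioxaborolan-2-yl)phenoxy]-1,4-bis(4-methoxyphenyl)but-2-yne | COc1ccc([C@H](C#C[C@H](Oc2cc(OCc3ccccc3)cc(OC)c2B2OC(C)(C)C(C)(C)O2)c2ccc(OC)cc2)Oc2cc(OCc3ccccc3)cc(OC)c2B2OC(C)(C)C(C)(C)O2)cc1 | intermediate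
20 | (2R,2'R,Z)-7,7'-bis(benzyloxy)-5,5'-dimethoxy-2,2'-bis(4-methoxyphenyl)-[3,3'-bichromanylidene]-4,4'-dione | COc1ccc([C@H]2Oc3cc(OCc4ccccc4)cc(OC)c3C(=O)/C2=C2\C(=O)c3c(OC)cc(OCc4ccccc4)cc3O[C@@H]2c2ccc(OC)cc2)cc1 | intermediate
21 | (2S,2''S)-7,7''-bis(benzyloxy)-5,5''-dimethoxy-2,2''-bis(4-methoxyphenyl)-3,3''-bichromane-4,4''-dione, C3/C3'' epimer mixture | COc1ccc([C@H]2Oc3cc(OCc4ccccc4)cc(OC)c3C(=O)C2C2C(=O)c3c(OC)cc(OCc4ccccc4)cc3O[C@@H]2c2ccc(OC)cc2)cc1 | intermediate
22 | (2S,3R,2''S,3''R)-7,7''-di-O-benzyl-4',4''',5,5''-tetramethylchamaejasmin | COc1ccc([C@H]2Oc3cc(OCc4ccccc4)cc(OC)c3C(=O)[C@@H]2[C@H]2C(=O)c3c(OC)cc(OCc4ccccc4)cc3O[C@@H]2c2ccc(OC)cc2)cc1 | intermediate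
23 | 4',4''',5,5''-tetramethylchamaejasmin (2S,3R,2''S,3''R) | COc1ccc([C@H]2Oc3cc(O)cc(OC)c3C(=O)[C@@H]2[C@H]2C(=O)c3c(OC)cc(O)cc3O[C@@H]2c2ccc(OC)cc2)cc1 | target

**Step count.** Total: 12 steps. Longest linear sequence: 11 steps (steps 1–3 and 5–12, from compound 1); the alkyne branch from 9 is 9 steps.

**Steps most likely to fail**

Step 9 (carbonylative bicyclisation). The aryl–palladium bond may add to the alkyne before CO inserts (5-exo carbopalladation), the vinylpalladium may couple with the second boronate without taking up CO, or protodeboronation and intermolecular coupling may win. The fallback uses known chemistry, without CO or boron, and sets out from 17. Bromine–lithium exchange (n-BuLi, THF, −78 °C) and quenching with N,N-dimethylformamide should give (1R,4R)-1,4-bis[5-(benzyloxy)-2-formyl-3-methoxyphenoxy]-1,4-bis(4-methoxyphenyl)but-2-yne F1. A thiazolium-derived N-heterocyclic carbene (3-benzyl-5-(2-hydroxyethyl)-4-methylthiazolium chloride, K2CO3, THF, 70 °C) should then hydroacylate the alkyne with one formyl group (6-exo-dig) to give the 3-alkylidenechroman-4-one aldehyde F2. An intramolecular Stetter reaction of the second formyl group on the enone of F2 closes the second pyranone in the same flask and gives diketone 21; the route is rejoined at 21, before step 11.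

Step 8 (lithiation–borylation). Proton transfer from the propargylic benzylic C–H to the aryllithium, anionic cyclisation onto the alkyne, or protodeboronation of the 2,6-dioxygenated arylboronate during isolation may erode the material. The fallback avoids carbanions altogether and makes no new compound (F0): from 17, a Miyaura borylation with 2 (PdCl2(dppf), KOAc, 1,4-dioxane, 80 °C) leads directly to 19, with 5-exo carbopalladation as the pathway to watch.

Step 7 (second O-arylation; step 5 shares the hazard). The secondary benzylic propargylic alkoxide may be oxidised to the ynone within the alkoxy-λ3-iodane instead of undergoing ligand coupling, or base may trigger propargyl–allenyl isomerisation. The fallback forms the C–O bond at carbon with inversion. From 14 and 9, the alkynylation of step 6 run with (R,R)-ProPhenol should give the C1-epimeric alcohol (1S,4R)-4-[5-(benzyloxy)-2-bromo-3-methoxyphenoxy]-1,4-bis(4-methoxyphenyl)but-2-yn-1-ol F3. From 5, copper-catalysed hydroxylation of the aryl iodide (CuI, 1,10-phenanthroline, KOH, DMSO/H2O, 100 °C; the bromide is left) gives 5-(benzyloxy)-2-bromo-3-methoxyphenol F4. A Mitsunobu etherification of F3 with F4 (PPh3, diisopropyl azodicarboxylate, toluene, 0 °C) returns to the route at 17; partial ionisation of the 4-methoxybenzylic centre is the point to monitor.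

**Further compounds**
F1 | step 9 | (1R,4R)-1,4-bis[5-(benzyloxy)-2-formyl-3-methoxyphenoxy]-1,4-bis(4-methoxyphenyl)but-2-yne | COc1ccc([C@H](C#C[C@H](Oc2cc(OCc3ccccc3)cc(OC)c2C=O)c2ccc(OC)cc2)Oc2cc(OCc3ccccc3)cc(OC)c2C=O)cc1
F2 | step 9 | 7-(benzyloxy)-5-methoxy-2-(4-methoxyphenyl)chroman-4-one carrying at C3 the exocyclic alkylidene =CH–CH(4-methoxyphenyl)–O–[5-(benzyloxy)-2-formyl-3-methoxyphenyl], carbinol centres as in 17 | COc1ccc([C@H]2Oc3cc(OCc4ccccc4)cc(OC)c3C(=O)/C2=C/[C@H](Oc2cc(OCc3ccccc3)cc(OC)c2C=O)c2ccc(OC)cc2)cc1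
F0 | step 8 | none | none
F3 | step 7 | (1S,4R)-4-[5-(benzyloxy)-2-bromo-3-methoxyphenoxy]-1,4-bis(4-methoxyphenyl)but-2-yn-1-ol | COc1ccc([C@H](C#C[C@@H](O)c2ccc(OC)cc2)Oc2cc(OCc3ccccc3)cc(OC)c2Br)cc1
F4 | step 7 | 5-(benzyloxy)-2-bromo-3-methoxyphenol | COc1cc(OCc2ccccc2)cc(O)c1Br
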